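Target is read here as made from starting material with one coupling partner each, with the second substrate drawing on the same coupling partner, so that where the partner falls short the yield of a flask is a division of that partner.

| flask | starting material | coupling partner | second substrate | free catalyst | remark | time |
|---|---|---|---|---|---|---|
| cedar | 0.20 M | 0.30 M | 0.20 M | 0.081 mM | run made earlier |  |
| maple | 0.20 M | 0.30 M | 0.20 M | 0.62 mM | run made earlier |  |
| larch | 0.20 M | 0.46 M | 0.20 M | 0.22 mM | run made earlier |  |
| Wednesday's | 0.80 M | 1.20 M | 0.200 M | 0.40 mM |  | 2.5 min |
| Friday's | 0.20 M | 0.300 M | 0.200 M | 0.22 mM |  | 2.5 min |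
| Saturday's | 0.10 M | 0.300 M | 0.200 M | 0.22 mM |  | 2.5 min |
| Thursday's | 0.20 M | 0.300 M | 0.100 M | 0.060 mM |  | 2.5 min |
| Tuesday's | 0.60 M | 0.300 M | 0.200 M | 0.22 mM |  | 2.5 min |

| run | time / s | target / % | starting material / % |
|---|---|---|---|
| cedar | 10.0 | 53.8 | 45.4 |
| cedar | 15.0 | 57.7 | 44.4 |
| cedar | 30.0 | 60.3 | 40.0 |
| cedar | 80.0 | 61.0 | 36.5 |
| maple | 20.0 | 64.0 | 36.8 |
| maple | 40.0 | 61.9 | 37.4 |
| maple | 60.0 | 63.2 | 36.9 |
| maple | 80.0 | 62.7 | 38.9 |
| larch | 10.0 | 93.3 | 5.1 |
| larch | 25.0 | 97.6 | 1.8 |
| larch | 50.0 | 99.6 | 0.3 |
| larch | 80.0 | 100.2 | 1.1 |

(each reading ± 1 percentage point)

- the numbers in the tables scatter by 1 percentage point (one standard deviation)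

* the flasks by amount of target, in percent of the starting material charged, highest first, at 2.5 min (Wednesday's / Friday's / Saturday's / Thursday's / Tuesday's)
* the same order at 8.0 s (Wednesday's / Friday's / Saturday's / Thursday's / Tuesday's)
* the amount of target, in percent of the starting material charged of the flask you put first, at 2.5 min
* the amount of target, in percent of the starting material charged of the flask you put last, at 2.5 min

The cedar and maple runs level off together, cedar at 61.0% and maple averaging 62.9%, with 0.081 mM and 0.62 mM of free catalyst, whereas larch, with 0.46 M of coupling partner, reaches 100.2%; the coupling partner is therefore read as the limiting reagent of cedar and maple. If maple's 0.30 M was shared out to the last, the second substrate took what target did not, leaving 13.0% of it against 37.1% of the starting material. If each substrate is used in proportion to its own amount, with partner and catalyst common to both, the logarithms of these fractions keep a fixed ratio whatever the catalyst does. This ratio of the logarithm of the fraction of second substrate left to that of starting material left, 2.06 in maple, is the selectivity factor.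

Tuesday's flask has the least partner per starting material, so it is reckoned here for last place, by a bracket separate from the forecast's reckoning. From above, 0.300 M of partner on 0.60 M of starting material allows 50.0% if the second substrate took none; from below, 16.7% remains if its 0.200 M went first. Taking the partner of Tuesday's flask as used to the last, as read in maple, and dividing it by the starting material plus the factor times the second substrate, both at their charges, gives a floor of 29.7%, because the second substrate thins faster than the starting material. Passing that floor through the factor gives Tuesday's flask a ceiling of 32.8%, and passing the ceiling back gives it a floor of 31.4%, both as good as the factor read from maple. Wednesday's, with 1.20 M of partner against 1.00 M of substrates together, has partner for both.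

The forecast gives Wednesday's > Saturday's > Thursday's > Friday's > Tuesday's at 2.5 min and Wednesday's > Saturday's > Friday's > Thursday's > Tuesday's at 8.0 s, with 100% (99% to 100.5%) first and 31.7% (29.5% to 34%) last, holding that “the partner is limiting and shared”; its 31.7% lies inside the bracket.

The flasks stand Wednesday's > Saturday's > Thursday's > Friday's > Tuesday's at 2.5 min and Wednesday's > Saturday's > Friday's > Thursday's > Tuesday's at 8.0 s, with 100% in Wednesday's and 31.6% in Tuesday's, inside the bracket, where 68% of the starting material and 45% of the second substrate's own charge remain beside 0% of the coupling partner, and the target still reads 31.6% at 25.0 min.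

    free catalyst → spent catalyst (k = 0.0357 s⁻¹)
    starting material + coupling partner + free catalyst → free catalyst + target (k = 12000 L² mol⁻² s⁻¹)
    second substrate + coupling partner + free catalyst → free catalyst + second product (k = 25500 L² mol⁻² s⁻¹)

Tuesday's recipe with 0.050 M of second substrate goes through the same reckoning, with a floor of 42.7% and a ceiling of 44.3%, and that neighbouring flask gives 44.1% of target.

The readings are simulated with constants of no real substance.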